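The earlier runs and the new flask were computed with constants of no real substance; the scatter is artificial.

In a one-step world, starting material and coupling partner meet at a rate k·S·P, with S and P their concentrations and k one constant, so I first held the earlier runs against that.

in all of them: starting material 0.50 M; free catalyst 50 mM

| charge | coupling partner | protic impurity | capture agent | temperature | remark | time |
|---|---|---|---|---|---|---|
| birch | 0.525 M | 0.067 M | 0.025 M | 50 °C | run made earlier |  |
| alder | 0.525 M | 0.15 M | 0.025 M | 72 °C | run made earlier |  |
| elm | 1.1 M | 0.10 M | 0.025 M | 50 °C | run made earlier |  |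
| grey | 0.525 M | 0.100 M | 0.0250 M | 40 °C |  | 2.5 d |
| ochre | 0.525 M | 0.100 M | 0.0250 M | 60 °C |  | 2.5 d |
| red | 0.525 M | 0.100 M | 0.0250 M | 80 °C |  | 2.5 d |

| run | time / h | starting material / % | trapped intermediate / % | catalyst intermediate A / % | product / % |
|---|---|---|---|---|---|
| birch | 6.00 | 86.5 | 1.0 | 0 | 12.1 |
| birch | 12.0 | 77.0 | 0.4 | 0.5 | 22.5 |
| birch | 15.0 | 72.4 | 0.8 | 1.1 | 26.0 |
| birch | 25.0 | 63.1 | 1.1 | 0.3 | 36.2 |
| alder | 0.667 | 94.8 | 0 | 0.3 | 4.0 |
| alder | 1.33 | 91.6 | 0 | 0.7 | 8.9 |
| alder | 3.00 | 83.7 | 0 | 0.5 | 16.8 |
| alder | 8.00 | 67.2 | 0 | 0 | 30.5 |
| elm | 3.00 | 86.7 | 0.1 | 0.3 | 11.5 |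
| elm | 8.00 | 71.9 | 1.1 | 1.0 | 26.8 |
| elm | 15.0 | 56.8 | 1.6 | 0 | 42.4 |
| elm | 25.0 | 41.6 | 1.3 | 0.8 | 57.7 |

(readings scatter by 0.5 percentage points)

- which of these there is most of at the end, counted by the starting material in it, grey (product / trapped intermediate / catalyst intermediate A / starting material)
- which of these there is most of at the end, counted by the starting material in it, ochre (product / trapped intermediate / catalyst intermediate A / starting material)
- which of these there is most of at the end, counted by the starting material in it, red (product / trapped intermediate / catalyst intermediate A / starting material)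
- final amount of the leader among these, as a percentage of the starting material charged, in grey
- final amount of the leader among these, as a percentage of the starting material charged, in ochre
- final amount of the leader among these, as a percentage of the starting material charged, in red



Elm had twice the partner of birch and at first lost starting material twice as fast, so I took the rate as first order in partner. If partner fell one for one with starting material, birch gave this k over its first stretch and between its last two readings:

k early = 0.0491 M⁻¹ h⁻¹, k late = 0.0377 M⁻¹ h⁻¹

That is a fall of 23.2%, so the one-step picture failed. My first objection was catalyst lost to the trapped intermediate. But birch's last reading holds 11.0% of the catalyst charged in that form, less than the fall, and alder's last reading shows 0%.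

So I supposed that each protic impurity spends one coupling partner. The partner then serves less starting material:

ceiling = (0.525 M − 0.100 M) / 0.50 M = 85.0%

This product ceiling is the share of the starting material that the partner can still convert once the impurity has had its share, which makes the partner the limiting reagent. Partner then equals S − g, with g = 0.0750 M in the new flasks. Taking birch's own g off its late stretch gave k = 0.0463 M⁻¹ h⁻¹, close to the early figure. The same treatment of alder gave 0.173 M⁻¹ h⁻¹, and the pair gave an activation energy of 55.7 kJ mol⁻¹. Integrating the rate k·S·(S − g):

ln(S/(S − g)) rises from its starting value by g·k·t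

This gave product 64.6% in ochre and 79.9% in red.

The objection here was grey: cold, its impurity may not be spent early, so the full deduction overstates what remains. I therefore bracketed grey's starting material between 56.6% with no deduction and 63.4% with the full one.

The forecast, “suggesting slow catalyst death”, put starting material ahead in grey at 61% and product ahead at 58% in ochre and 67% in red, both below my figures.

The flasks gave starting material at 58.7% in grey, and product at 64.9% in ochre and 78.2% in red.

    coupling partner + protic impurity → quenched reagent (k = 0.288 M⁻¹ h⁻¹, Ea = 72.0 kJ mol⁻¹)
    catalyst intermediate B → free catalyst + product (k = 4.79 h⁻¹, Ea = 103 kJ mol⁻¹)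
    starting material + free catalyst ⇌ catalyst intermediate A (K = 0.260 M⁻¹, k = 1.08 M⁻¹ h⁻¹, Ea = 86.0 kJ mol⁻¹, ΔH = −38.0 kJ mol⁻¹)
    coupling partner + catalyst intermediate A → catalyst intermediate B (k = 3.36 M⁻¹ h⁻¹, Ea = 79.0 kJ mol⁻¹)
    catalyst intermediate B + capture agent → trapped intermediate (k = 11.5 M⁻¹ h⁻¹, Ea = 60.0 kJ mol⁻¹)
    (constants at 40 °C)

The charged protic impurity could take 19.0% of the coupling partner, and in grey it was down to 3.91% of its own charge at 1.25 d, with 0.0996 M of quenched reagent standing at 2.50 d. At the end of grey, protic impurity stood at 0.43% of its charge, less than the 59% of starting material left. Red held 84.3% product at 25.0 d, under the ceiling of 85.0%. For a repeat of grey at 65 °C, the same line gives 69.7%, and that flask held 69.3%.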